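A ratio carried this flask for me: the partner the charges can claim, divided by the partner charged. It contains no time and no rate constant, so I could bound it before knowing any speed.

in all of them: starting material 0.53 M; partner 1.33 M; third substrate 0.106 M
- zeta: second substrate 0.80 M (in portions, 4); run made earlier; portions every 15 min
- flask: second substrate 0.530 M (in portions, 4); the portions of second substrate follow each other after 15 min, the first at the start; time 30 h

- zeta (time / h: target / %, self-condensation product / %): 0.200: 10.3, 17.9; 0.667: 24.0, 36.6; 1.00: 29.6, 40.6; 1.50: 34.6, 43.8; 2.50: 41.4, 47.6; 3.00: 41.9, 48.5

(scatter of a reading: 0.5 percentage points)

- a species is counted by the starting material in it: one self-condensation product counts as two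

* the target in the flask at 30 h, as a percentage of the starting material charged
* the self-condensation product in the flask at 30 h, as a percentage of the starting material charged
* concentration of partner at 30 h, in M

I assumed that each second substrate, each third substrate and each starting material going to target takes one partner, while self-condensation takes none. For the bound from above, I let the flask's target be the 41.9 % that the zeta run read at 3.00 h and let nothing else use partner, which left 83.3 % of the charge. For the crude bound from below, I let both substrates react completely and the starting material go wholly to target, which left 12.3 %.

I tightened that lower bound with the zeta reading of 48.5 % self-condensation product at 3.00 h, which I took over to the flask as an estimate, the two having the same charges of starting material and partner. That put target at 51.5 % in my reckoning, and the demand ratio, claimable partner over charged partner, came to 68.3 %. That is below one, so on my assumption partner was in excess, not the limiting reagent, and the floor rose to 31.7 %. I fitted no speed for second substrate to the readings, so my bracket stopped there. I leaned towards its floor as a guess, since 30 h is ten times the last reading.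

The forecast gave 48 % target, 50 % self-condensation product and 1.075 M partner, “assuming 1:1 consumption”. That partner is 80.8 % of the charge, inside my bracket and near its top, whereas I leaned towards the bottom.

The flask gave 50.9 % target, 49.1 % self-condensation product and 0.451 M partner, which is 33.9 % of its charge.

    second substrate + partner → second product (k = 4.90 × 10⁻⁵ M⁻¹ s⁻¹)
    starting material + partner → target (k = 1.30 × 10⁻⁴ M⁻¹ s⁻¹)
    2 starting material → self-condensation product (k = 3.30 × 10⁻⁴ M⁻¹ s⁻¹)
    third substrate + partner → third product (k = 3.90 × 10⁻⁴ M⁻¹ s⁻¹)

The step from second substrate and partner was using partner 4.5 times as fast as the step to target at 4.53 h, and 260 times as fast at 30.0 h. Target meanwhile stood at 50.7 % at 15.0 h and 50.9 % at 30.0 h. The flask had used 66.1 % of its partner against the demand ratio of 68.3 %, with 5.0 % of its second substrate left. The neighbouring flask, whose charge of second substrate is 2.1 M, has a demand ratio of 186 %, above one, and it ended with 53 % of its second substrate and 0.097 % of its partner left.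

The data stem from a simulated flask with constants of no real substance, noise included.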